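**Plan**

- Numbering: C10 is the methyl-bearing quaternary ring carbon (its CH2CO2H arm is C1–C2), C5 the ring CH carrying CMe2CO2H (C4–C3), then C6, C7 (OAc), C8 (OH), C9 (ring-fusion H), C11 (OBz), C12, C13 (Me, vinyl), C14 (C=O). β is the face of the C10 methyl.
- Cuts, in order: the two acids are rejoined as the C2–C3 bond of a six-membered ring A (enol ether ozonolysis); then the C13–vinyl bond, the two esters and the C8–OH are removed; ring B is opened at C9–C10 and C7–C8 by a Diels–Alder transform.
- Enabling feature: ring C has para oxygens at C11 and C14 beside the C13 methyl (the toluquinone pattern), C7 carries an oxygen at the end of a C10=C5–C6=C7 diene, and the acid arms on C10 and C5 are the two halves of a carbocycle that can lock the C10=C5 geometry.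
- Forward: ring A (from 2,2-dimethylcyclohexane-1,3-dione) becomes a 1-silyloxydiene; ring C comes from 4-methoxy-2-methylphenol as the quinone mono-ketal, whose single ketone fixes regiochemistry and later enolisation; ring B closes in the cycloaddition; ring A is reopened near the end.
- Stereochemistry: C7, C8, C9, C10 from the catalysed endo cycloaddition; 8β-OH by convex-face enolate oxidation; C9 by equilibration to the trans fusion; C5 by hydrogen-atom-transfer reduction; C11 by 8-OH-directed hydride delivery; C13 by vinylation anti to the axial 8β-silyloxy group.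

Key step: step 8

Assumption: the oxazaborolidinium ion made from (R)-diphenylprolinol is taken to expose the dienone face that gives the step 8 adduct as drawn; if the sense proves opposite, its (S) antipode is the catalyst.

**Step 1**
Reactants: 1 2,2-dimethylcyclohexane-1,3-dione
Product: 2 6,6-dimethyl-1,4-dioxaspiro[4.5]decan-7-one
Conditions: HOCH2CH2OH (1.05 equiv), p-TsOH·H2O (cat.), benzene, reflux, Dean–Stark
Reagents that add atoms: ethylene glycol, OCCO
Why: Acid-catalysed ketalisation should stop at the mono-dioxolane because the second carbonyl, now flanked by the gem-dimethyl carbon and the spiro centre, ketalises much more slowly.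

**Step 2**
Reactants: 2 6,6-dimethyl-1,4-dioxaspiro[4.5]decan-7-one
Product: 4 6,6,8-trimethyl-1,4-dioxaspiro[4.5]decan-7-one (racemic), via lithium enolate 3 (not isolated)
Conditions: LiN(i-Pr)2, THF, −78 °C; MeI, −78 → 0 °C
Reagents that add atoms: iodomethane, CI
Why: Enolate alkylation is regiochemically unambiguous because only one α-carbon (C10 of the target) bears hydrogens; the new stereocentre is erased in step 5.

**Step 3**
Reactants: 4 6,6,8-trimethyl-1,4-dioxaspiro[4.5]decan-7-one
Product: 5 7-ethynyl-6,6,8-trimethyl-1,4-dioxaspiro[4.5]decan-7-ol (diastereomer mixture)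
Conditions: HC≡CMgBr (3 equiv), THF, 0 °C → rt; aq. NH4Cl
Reagents that add atoms: ethynylmagnesium bromide, C#C[Mg]Br
Why: Grignard 1,2-addition of the small sp nucleophile is the standard entry to 1-ethynyl-2,2,6-trimethylcyclohexanols, and both carbinol epimers converge in step 4.

**Step 4**
Reactants: 5 7-ethynyl-6,6,8-trimethyl-1,4-dioxaspiro[4.5]decan-7-ol
Product: 6 2-(6,6,8-trimethyl-1,4-dioxaspiro[4.5]decan-7-ylidene)acetaldehyde (E/Z mixture, racemic)
Conditions: VO(OSiPh3)3 (5 mol%), Ph3SiOH (20 mol%), xylene, 140 °C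
Reagents that add atoms: none
Why: The vanadate-catalysed Meyer–Schuster rearrangement (1,3-oxygen shift through the propargyl vanadate) should give the enal without acid, sparing the dioxolane and avoiding the Rupe pathway.

**Step 5**
Reactants: 6 2-(6,6,8-trimethyl-1,4-dioxaspiro[4.5]decan-7-ylidene)acetaldehyde
Product: 7 tert-butyldimethyl{[(E)-2-(6,6,8-trimethyl-1,4-dioxaspiro[4.5]dec-7-en-7-yl)ethenyl]oxy}silane (ring A diene C10=C5–C6=C7–OTBS)
Conditions: TBSOTf, Et3N, CH2Cl2, 0 °C → rt
Reagents that add atoms: tert-butyldimethylsilyl triflate, CC(C)(C)[Si](C)(C)OS(=O)(=O)C(F)(F)F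
Why: Soft vinylogous enolisation (O-silylation of the s-trans enal, then loss of the only γ-hydrogen at the ring CH) should give the tetrasubstituted ring alkene and the E enol ether, removing both stereo-elements of 6.

**Step 6**
Reactants: 8 4-methoxy-2-methylphenol
Product: 9 4,4-dimethoxy-2-methylcyclohexa-2,5-dien-1-one
Conditions: PhI(OAc)2, MeOH, 0 °C
Reagents that add atoms: methanol, CO
Why: Oxidative dearomatisation of a para-methoxyphenol in methanol is the standard route to quinone monoketals and places the free ketone beside the methyl-bearing carbon (C14 next to C13).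

**Step 7**
Reactants: 9 4,4-dimethoxy-2-methylcyclohexa-2,5-dien-1-one
Product: 10 7-methyl-1,4-dioxaspiro[4.5]deca-6,9-dien-8-one (2-methyl-1,4-benzoquinone 4-ethylene ketal)
Conditions: HOCH2CH2OH, BF3·OEt2 (cat.), DME, 0 °C → rt
Reagents that add atoms: ethylene glycol, OCCO
Why: Acid-catalysed transketalisation gives the cyclic ketal, which re-closes after any ionisation and should therefore tolerate the Lewis acid of step 8.

**Step 8**
Reactants: 7 ring A silyloxydiene; 10 2-methylbenzoquinone mono-ketal
Product: 11 endo adduct (cis B/C tricyclic enone: C14 ketone, C12=C13, C5=C6, 7α-OTBS, H8β, H9β, 10β-Me, dioxolanes at C3 and C11)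
Conditions: (R)-B-(o-tolyl)-α,α-diphenylprolinol oxazaborolidine (24 mol%)/HNTf2 (20 mol%), CH2Cl2, −78 → −20 °C
Reagents that add atoms: none
Why: A Lewis-acid-catalysed, concerted but asynchronous [4+2] cycloaddition, whose closest known type is the oxazaborolidinium-catalysed Diels–Alder reaction of quinones and quinone monoketals with oxygenated or vinylcyclohexene dienes. The cation binds the only ketone of 10 at the lone pair syn to C8–H, so the unsubstituted C8=C9 bond reacts; the donor-bearing C7 joins the α-carbon C8 and C10 joins the β-carbon C9 (ortho rule). Ring B closes as a cyclohexene by suprafacial formation of C7–C8 and C9–C10 through the endo transition state. C8 and C9 are set cis by suprafacial addition to the ring alkene; C7 by the E enol ether, whose outside silyloxy group ends cis to the endo dienone ring and so trans to H8; C10 by ring A, which forces its methyl into the inside position and so cis to H9. The absolute sense comes from the chiral cation shielding one face of the bound dienone. The step needs regio-, site-, endo and facial selectivity, secured by the C7 oxygen, the C13 methyl, secondary overlap with the dienone and the catalyst respectively.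

**Step 9**
Reactants: 11 endo adduct
Product: 13 8β-hydroxy enone, via potassium dienolate 12 (not isolated)
Conditions: KN(SiMe3)2, THF, −78 °C; 2-(phenylsulfonyl)-3-phenyloxaziridine, −78 °C; aq. NH4Cl
Reagents that add atoms: 2-(phenylsulfonyl)-3-phenyloxaziridine, O=S(=O)(c1ccccc1)N1OC1c1ccccc1
Why: In this oxaziridine α'-hydroxylation of an enone enolate, C8–H is the only enolisable position (C11 is a quaternary ketal carbon), and the oxidant should attack the convex β face, cis to H9 and anti to the 7α-silyloxy group, giving 8β-OH with the cis fusion retained.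

**Step 10**
Reactants: 13 8β-hydroxy enone
Product: 14 8β-hydroxy ketone with saturated C12–C13 (C13 epimers)
Conditions: H2 (1 atm), Pd/C, EtOAc, rt
Reagents that add atoms: none
Why: Heterogeneous hydrogenation should reduce the conjugated C12=C13 bond and leave the hindered C5=C6 bond; removing the enone first keeps the later hydroxy diketone from dehydrating to a quinone, and C13 is equilibrated in step 12.

**Step 11**
Reactants: 14 8β-hydroxy ketone
Product: 15 cis-fused 3,11,14-triketone (C5=C6, 9β-H, 8β-OH, 7α-OTBS)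
Conditions: p-TsOH·H2O (cat.), acetone–H2O (10:1), 40 °C
Reagents that add atoms: water, O
Why: Acid-catalysed deketalisation should remove both dioxolanes, while the hindered secondary silyl ether and the tertiary alcohol tolerate the dilute acid.

**Step 12**
Reactants: 15 cis-fused triketone
Product: 16 trans-fused 3,11,14-triketone (C5=C6, 9α-H, 13α-Me)
Conditions: DBU (0.3 equiv), CH2Cl2, 0 °C → rt
Reagents that add atoms: none
Why: Base-mediated epimerisation α to the C11 and C14 ketones under thermodynamic control should invert C9, relieving the syn-axial contact between C11 and the 7α-silyloxy group and giving the steroid-like trans B/C fusion, while the C13 methyl settles equatorial; the mild amine base is chosen to outpace E1cB loss of the 8-hydroxyl.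

**Step 13**
Reactants: 16 trans-fused triketone
Product: 17 5α-saturated triketone (trans A/B, trans B/C)
Conditions: Mn(dpm)3 (10 mol%; dpm = dipivaloylmethanate), PhSiH3, t-BuOOH, i-PrOH, rt
Reagents that add atoms: none
Why: Metal-hydride hydrogen-atom-transfer hydrogenation suits hindered trisubstituted alkenes, and the tertiary C5 radical should accept hydrogen axially on the α face, anti to the C10 and 4β methyls, giving the trans A/B fusion.

**Step 14**
Reactants: 17 5α-saturated triketone
Product: 18 11α-alcohol (8β,11α-diol)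
Conditions: Me4NBH(OAc)3, MeCN–AcOH (1:1), −30 → −20 °C
Reagents that add atoms: none
Why: In this Evans–Saksena reduction the axial 8β-OH binds boron and delivers hydride to the β face of C11 through a six-membered chair, giving the equatorial 11α-alcohol (1,3-anti diol); the unactivated C3 ketone and the hindered C14 ketone, reachable only through a five-membered delivery, should remain.

**Step 15**
Reactants: 18 11α-alcohol
Product: 19 11α-benzoate
Conditions: BzCl, pyridine, DMAP (cat.), CH2Cl2, 0 °C → rt
Reagents that add atoms: benzoyl chloride, O=C(Cl)c1ccccc1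
Why: Nucleophile-catalysed acylation should take the only secondary alcohol, the tertiary 8-OH being inert.

**Step 16**
Reactants: 19 11α-benzoate
Product: 20 C2=C3 triethylsilyl enol ether 8-O-triethylsilyl ether
Conditions: TESOTf (2.5 equiv), Et3N, CH2Cl2, −78 → −20 °C
Reagents that add atoms: triethylsilyl triflate, CC[Si](CC)(CC)OS(=O)(=O)C(F)(F)F
Why: Soft enolisation and O-silylation should enolise the C3 ketone toward its only α-CH2 (C2) and silylate the tertiary 8-OH, while the C14 ketone, flanked by quaternary C8 and tertiary C13, is too hindered at low temperature; the enol ether masks C3 in step 17 and is the handle for ring opening.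

**Step 17**
Reactants: 20 bis-silylated ketone
Product: 22 13α-vinyl-13β-methyl ketone, via lithium enolate 21 (not isolated)
Conditions: LiN(SiMe3)2, Pd2(dba)3 (5 mol%), P(t-Bu)3 (12 mol%), vinyl bromide (1 M in THF), toluene, rt → 45 °C
Reagents that add atoms: vinyl bromide, C=CBr
Why: In this palladium-catalysed α-vinylation of a ketone enolate C13 is the only enolisable carbon, and the vinylpalladium species should bind the enolate face anti to the axial 8β-silyloxy group, so the vinyl group enters α and the methyl becomes axial β.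

**Step 18**
Reactants: 22 13α-vinyl ketone
Product: 24 C2 aldehyde C3 carboxylic acid (ring A opened), via methoxy hydroperoxide silyl ester 23 (not isolated)
Conditions: O3, CH2Cl2–MeOH (4:1), NaHCO3, Sudan Red 7B, −78 °C; Me2S, −78 °C → rt
Reagents that add atoms: ozone, [O-][O+]=O
Why: Ozonolysis of the silyl enol ether gives the C3 silyl ester (acid on work-up) and the C2 aldehyde; the electron-rich enol ether should react far faster than the neopentyl monosubstituted vinyl group, and the dye marks the end point.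

**Step 19**
Reactants: 24 aldehyde acid
Product: 25 2,3-seco diacid (7α-OTBS, 8β-OTES)
Conditions: NaClO2, NaH2PO4, 2-methyl-2-butene, t-BuOH–H2O, 0 °C → rt
Reagents that add atoms: sodium chlorite, [Na+].[O-]Cl=O
Why: Pinnick oxidation converts the aldehyde to the acid while the alkene scavenger protects the vinyl group from hypochlorous acid.

**Step 20**
Reactants: 25 bis-silylated diacid
Product: 26 7α,8β-diol diacid
Conditions: 48% aq. HF, MeCN, 0 °C → rt
Reagents that add atoms: none
Why: Fluoride-mediated desilylation should cleave both silyl ethers, with the benzoate, the vinyl group and the non-enolisable α-ketol stable to the acidic medium.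

**Step 21**
Reactants: 26 diol diacid
Product: 27 CNP0315860.1 (target)
Conditions: Ac2O, pyridine, DMAP (cat.), CH2Cl2, 0 °C → rt; aqueous work-up at pH 3
Reagents that add atoms: acetic anhydride, CC(=O)OC(C)=O
Why: Nucleophile-catalysed acetylation should take the secondary axial 7α-OH only, the tertiary 8-OH being inert and the carboxylic acids being returned unchanged by the aqueous work-up.

**Compound list**

1 | 2,2-dimethylcyclohexane-1,3-dione | CC1(C)C(=O)CCCC1=O | starting material
2 | 6,6-dimethyl-1,4-dioxaspiro[4.5]decan-7-one | CC1(C)C(=O)CCCC12OCCO2 | intermediate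
3 | lithium enolate of 2 | [Li+].CC1(C)C([O-])=CCCC12OCCO2 | intermediate (not isolated)
4 | 6,6,8-trimethyl-1,4-dioxaspiro[4.5]decan-7-one, racemic | CC1CCC2(OCCO2)C(C)(C)C1=O | intermediate
5 | 7-ethynyl-6,6,8-trimethyl-1,4-dioxaspiro[4.5]decan-7-ol, diastereomer mixture | CC1CCC2(OCCO2)C(C)(C)C1(O)C#C | intermediate
6 | 2-(6,6,8-trimethyl-1,4-dioxaspiro[4.5]decan-7-ylidene)acetaldehyde, E/Z mixture | CC1CCC2(OCCO2)C(C)(C)C1=CC=O | intermediate
7 | (E)-silyloxydiene: 7-[2-(tert-butyldimethylsilyloxy)ethenyl]-6,6,8-trimethyl-1,4-dioxaspiro[4.5]dec-7-ene | CC1=C(/C=C/O[Si](C)(C)C(C)(C)C)C(C)(C)C2(CC1)OCCO2 | intermediate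
8 | 4-methoxy-2-methylphenol | COc1ccc(O)c(C)c1 | starting material
9 | 4,4-dimethoxy-2-methylcyclohexa-2,5-dien-1-one | COC1(OC)C=CC(=O)C(C)=C1 | intermediate
10 | 7-methyl-1,4-dioxaspiro[4.5]deca-6,9-dien-8-one | CC1=CC2(OCCO2)C=CC1=O | intermediate
11 | endo adduct: cis B/C, C14 enone (C12=C13), C5=C6, 7α-OTBS, 8β-H, 9β-H, 10β-Me, dioxolanes at C3 and C11 | CC1=CC2(OCCO2)[C@H]3[C@@]4(C)CCC5(OCCO5)C(C)(C)C4=C[C@@H](O[Si](C)(C)C(C)(C)C)[C@H]3C1=O | intermediate
12 | potassium C8=C14 dienolate of 11 | [K+].CC1=CC2(OCCO2)[C@H]3[C@@]4(C)CCC5(OCCO5)C(C)(C)C4=C[C@@H](O[Si](C)(C)C(C)(C)C)C3=C1[O-] | intermediate (not isolated)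
13 | 8β-hydroxy enone (otherwise as 11) | CC1=CC2(OCCO2)[C@H]3[C@@]4(C)CCC5(OCCO5)C(C)(C)C4=C[C@@H](O[Si](C)(C)C(C)(C)C)[C@@]3(O)C1=O | intermediate
14 | 8β-hydroxy-14-ketone, C12–C13 saturated, C13 epimers | CC1CC2(OCCO2)[C@H]3[C@@]4(C)CCC5(OCCO5)C(C)(C)C4=C[C@@H](O[Si](C)(C)C(C)(C)C)[C@@]3(O)C1=O | intermediate
15 | cis B/C 3,11,14-triketone: C5=C6, 9β-H, 8β-OH, 7α-OTBS, C13 epimers | CC1CC(=O)[C@H]2[C@@]3(C)CCC(=O)C(C)(C)C3=C[C@@H](O[Si](C)(C)C(C)(C)C)[C@@]2(O)C1=O | intermediate
16 | trans B/C 3,11,14-triketone: C5=C6, 9α-H, 13α-Me, 8β-OH, 7α-OTBS | C[C@H]1CC(=O)[C@@H]2[C@@]3(C)CCC(=O)C(C)(C)C3=C[C@@H](O[Si](C)(C)C(C)(C)C)[C@@]2(O)C1=O | intermediate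
17 | 5α-H saturated triketone (all-trans) | C[C@H]1CC(=O)[C@@H]2[C@@]3(C)CCC(=O)C(C)(C)[C@@H]3C[C@@H](O[Si](C)(C)C(C)(C)C)[C@@]2(O)C1=O | intermediate
18 | 11α-alcohol (8β,11α-diol, 3,14-diketone) | C[C@H]1C[C@@H](O)[C@@H]2[C@@]3(C)CCC(=O)C(C)(C)[C@@H]3C[C@@H](O[Si](C)(C)C(C)(C)C)[C@@]2(O)C1=O | intermediate
19 | 11α-benzoate | C[C@H]1C[C@@H](OC(=O)c2ccccc2)[C@@H]2[C@@]3(C)CCC(=O)C(C)(C)[C@@H]3C[C@@H](O[Si](C)(C)C(C)(C)C)[C@@]2(O)C1=O | intermediate
20 | C2=C3 triethylsilyl enol ether, 8β-OTES, 7α-OTBS, 11α-OBz, 14-ketone | C[C@H]1C[C@@H](OC(=O)c2ccccc2)[C@@H]2[C@@]3(C)CC=C(O[Si](CC)(CC)CC)C(C)(C)[C@@H]3C[C@@H](O[Si](C)(C)C(C)(C)C)[C@@]2(O[Si](CC)(CC)CC)C1=O | intermediate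
21 | lithium C13=C14 enolate of 20 | [Li+].CC=1C[C@@H](OC(=O)c2ccccc2)[C@@H]2[C@@]3(C)CC=C(O[Si](CC)(CC)CC)C(C)(C)[C@@H]3C[C@@H](O[Si](C)(C)C(C)(C)C)[C@@]2(O[Si](CC)(CC)CC)C=1[O-] | intermediate (not isolated)
22 | 13α-vinyl-13β-methyl ketone (otherwise as 20) | C=C[C@@]1(C)C[C@@H](OC(=O)c2ccccc2)[C@@H]2[C@@]3(C)CC=C(O[Si](CC)(CC)CC)C(C)(C)[C@@H]3C[C@@H](O[Si](C)(C)C(C)(C)C)[C@@]2(O[Si](CC)(CC)CC)C1=O | intermediate
23 | ring-opened C2 methoxy hydroperoxide, C3 triethylsilyl ester | C=C[C@@]1(C)C[C@@H](OC(=O)c2ccccc2)[C@@H]2[C@@](C)(CC(OC)OO)[C@H](C(C)(C)C(=O)O[Si](CC)(CC)CC)C[C@@H](O[Si](C)(C)C(C)(C)C)[C@@]2(O[Si](CC)(CC)CC)C1=O | intermediate (not isolated)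
24 | C2 aldehyde, C3 acid (7α-OTBS, 8β-OTES) | C=C[C@@]1(C)C[C@@H](OC(=O)c2ccccc2)[C@@H]2[C@@](C)(CC=O)[C@H](C(C)(C)C(=O)O)C[C@@H](O[Si](C)(C)C(C)(C)C)[C@@]2(O[Si](CC)(CC)CC)C1=O | intermediate
25 | 2,3-seco diacid (7α-OTBS, 8β-OTES) | C=C[C@@]1(C)C[C@@H](OC(=O)c2ccccc2)[C@@H]2[C@@](C)(CC(=O)O)[C@H](C(C)(C)C(=O)O)C[C@@H](O[Si](C)(C)C(C)(C)C)[C@@]2(O[Si](CC)(CC)CC)C1=O | intermediate
26 | 7α,8β-diol diacid | C=C[C@@]1(C)C[C@@H](OC(=O)c2ccccc2)[C@@H]2[C@@](C)(CC(=O)O)[C@H](C(C)(C)C(=O)O)C[C@@H](O)[C@@]2(O)C1=O | intermediate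
27 | CNP0315860.1 (7α-acetate, 8β-OH, 11α-benzoate, 13α-vinyl, 14-ketone, 2,3-seco diacid) | C=C[C@@]1(C)C[C@@H](OC(=O)c2ccccc2)[C@@H]2[C@@](C)(CC(=O)O)[C@H](C(C)(C)C(=O)O)C[C@@H](OC(C)=O)[C@@]2(O)C1=O | target

**Count**

Total steps: 21. Longest linear sequence: 19 steps (steps 1–5 and 8–21, from 1).

**Steps most likely to fail**

Step 8. The cycloaddition may be slow because the fully substituted C10 terminus must lead the bond formation next to the spiroketal. The cationic catalyst may also protodesilylate the dienol ether, or divert it into a stepwise Mukaiyama–Michael addition that erodes the endo outcome at C7. The fallback replaces catalyst control by auxiliary control under pressure and sets out from 9 and 7. Dimethyl ketal 9 would be transketalised with (R,R)-hydrobenzoin (BF3·OEt2, DME) to the C2-symmetric diphenyl spiroketal dienone F1. F1 and 7 would be combined without Lewis acid at 12–15 kbar in CH2Cl2 at room temperature, the phenyl group beside C9 selecting the dienone face, to give the endo adduct F2; the antipodal diol would be taken if the sense is opposite. Hydroxylation as in step 9 would give the 8β-hydroxy enone F3, and hydrogenation as in step 10 the saturated hydroxy ketone F4. Hydrolysis of both ketals with p-TsOH in aqueous acetone brings the sequence back to the route at 15.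

Step 17. Enolisation of the axial C13–H beside the silyloxy group, or reductive elimination at the congested carbon, may be too slow, and some β-face attack is possible. The fallback builds the vinyl group by aldol addition and dehydration and sets out from 20. The potassium enolate (KN(SiMe3)2, THF, −78 → −40 °C) would be added to acetaldehyde at −78 °C and quenched cold to give the 13α-(1-hydroxyethyl) ketone F5. Syn-elimination with methyl N-(triethylammoniosulfonyl)carbamate in toluene at 70 °C can only form the terminal alkene and returns to the route at 22.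

Step 13. The C5 radical may undergo a 1,2-acyl shift onto the neighbouring C3 ketone, a ketone may be reduced, or hydrogen may arrive on the β face. The fallback uses hydroxyl-directed hydrogenation and sets out from 16. HF·pyridine in THF would free the allylic alcohol to give the 7α,8β-diol alkene F6. Hydrogenation with [Ir(cod)(PCy3)(py)]PF6 and H2 in CH2Cl2, directed by the allylic 7α-OH, should deliver hydrogen to the α face and give the 5α-saturated diol F7. Silylation of the secondary alcohol alone (TBSCl, imidazole, DMF) returns to the route at 17.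

**Further compounds**

F1 | step 8 | (2R,3R)-7-methyl-2,3-diphenyl-1,4-dioxaspiro[4.5]deca-6,9-dien-8-one | CC1=CC2(O[C@H](c3ccccc3)[C@@H](c3ccccc3)O2)C=CC1=O
F2 | step 8 | endo adduct as 11 with the C11 ketal as the (R,R)-diphenyldioxolane | CC1=CC2(O[C@H](c3ccccc3)[C@@H](c3ccccc3)O2)[C@H]4[C@@]5(C)CCC6(OCCO6)C(C)(C)C5=C[C@@H](O[Si](C)(C)C(C)(C)C)[C@H]4C1=O
F3 | step 8 | 8β-hydroxy enone as 13 with the (R,R)-diphenyldioxolane at C11 | CC1=CC2(O[C@H](c3ccccc3)[C@@H](c3ccccc3)O2)[C@H]4[C@@]5(C)CCC6(OCCO6)C(C)(C)C5=C[C@@H](O[Si](C)(C)C(C)(C)C)[C@@]4(O)C1=O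
F4 | step 8 | C12–C13 saturated hydroxy ketone as 14 with the (R,R)-diphenyldioxolane at C11, C13 epimers | CC1CC2(O[C@H](c3ccccc3)[C@@H](c3ccccc3)O2)[C@H]4[C@@]5(C)CCC6(OCCO6)C(C)(C)C5=C[C@@H](O[Si](C)(C)C(C)(C)C)[C@@]4(O)C1=O
F5 | step 17 | 13α-(1-hydroxyethyl)-13β-methyl ketone (otherwise as 20, carbinol epimers) | CC(O)[C@@]1(C)C[C@@H](OC(=O)c2ccccc2)[C@@H]2[C@@]3(C)CC=C(O[Si](CC)(CC)CC)C(C)(C)[C@@H]3C[C@@H](O[Si](C)(C)C(C)(C)C)[C@@]2(O[Si](CC)(CC)CC)C1=O
F6 | step 13 | 7α,8β-diol of the trans B/C triketone with C5=C6 | C[C@H]1CC(=O)[C@@H]2[C@@]3(C)CCC(=O)C(C)(C)C3=C[C@@H](O)[C@@]2(O)C1=O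
F7 | step 13 | 5α-H saturated 7α,8β-diol triketone | C[C@H]1CC(=O)[C@@H]2[C@@]3(C)CCC(=O)C(C)(C)[C@@H]3C[C@@H](O)[C@@]2(O)C1=O
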